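## Retrosynthetic overview

1. The 2,5-dihydrofuran ring (5',8'-epoxide) is closed last, by the biogenetic acid-catalysed rearrangement of a 5',6'-epoxide on the complete C40 polyene beside the free cis-5,6-diol; C8' is set in that step by a chiral acid.
2. The C40 epoxy-diol is cut at C11=C12 and C11'=C12' into a C10 bis(phosphonium) salt and two C15 dienals, joined by two Wittig reactions in one flask.
3. Both C15 dienals come from one vinyl epoxide: the epoxy dienal itself, and the cis-diol dienal (stored as cyclic carbonate) by palladium/CO2 opening of that epoxide with retention.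
4. The C15 epoxy dienal goes back to β-cyclocitral: Sharpless epoxidation of β-cyclogeraniol sets C5 and C6 of both ends, followed by a C5 Horner–Wadsworth–Emmons extension.
5. Order of ring formation: cyclohexane rings bought with β-cyclocitral; oxirane (step 2); temporary cyclic carbonate (step 6); dihydrofuran (step 10).

Assumption: the target is read as (5R,6S,5'R,8'S)-5',8'-epoxy-5,6,5',8'-tetrahydro-β,β-carotene-5,6-diol (carotenoid numbering for C40 compounds), i.e. a cis-5,6-diol at one end and a 5,8-furanoid ring at the other whose C8' polyene substituent is cis to the 5'-methyl.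

Assumption: 11Z/11'Z isomers formed in the Wittig reactions are not numbered separately; they are converged to all-E by heating inside step 9, and compounds 12 to 14 are drawn all-E.

## Route

Step 1
Reactants: 1 β-cyclocitral (2,6,6-trimethylcyclohex-1-ene-1-carbaldehyde)
Product: 2 β-cyclogeraniol ((2,6,6-trimethylcyclohex-1-en-1-yl)methanol)
Conditions: NaBH4, MeOH, 0 °C
Reagents that add atoms: none
Why: Sodium borohydride 1,2-reduction of the hindered conjugated aldehyde gives the allylic alcohol needed to direct the epoxidation; no stereocenter is formed.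

Step 2
Reactants: 2 β-cyclogeraniol
Product: 3 [(1R,6R)-2,2,6-trimethyl-7-oxabicyclo[4.1.0]heptan-1-yl]methanol
Conditions: Ti(OiPr)4 (0.2 equiv), D-(−)-diethyl tartrate (0.25 equiv), t-BuOOH (2 equiv, decane), 4 Å MS, CH2Cl2, −20 °C
Reagents that add atoms: tert-butyl hydroperoxide, CC(C)(C)OO
Why: Katsuki–Sharpless asymmetric epoxidation: the allylic hydroxyl binds the titanium–tartrate–peroxide complex, which with D-(−)-diethyl tartrate delivers oxygen to the face of the tetrasubstituted ring double bond that gives the (1R,6R) oxirane, so C5 and C6 (carotenoid numbering) of both end groups are set here.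

Step 3
Reactants: 3 [(1R,6R)-2,2,6-trimethyl-7-oxabicyclo[4.1.0]heptan-1-yl]methanol
Product: 4 (1S,6R)-2,2,6-trimethyl-7-oxabicyclo[4.1.0]heptane-1-carbaldehyde
Conditions: nPr4N[RuO4] (5 mol %), N-methylmorpholine N-oxide (1.5 equiv), 4 Å MS, CH2Cl2, 20 °C
Reagents that add atoms: none
Why: Ley–Griffith oxidation under neutral anhydrous conditions gives the aldehyde without opening the oxirane; the α-carbon is quaternary and cannot epimerise (the C1 descriptor changes from R to S only through the priority change).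

Step 4
Reactants: 4 (1S,6R)-2,2,6-trimethyl-7-oxabicyclo[4.1.0]heptane-1-carbaldehyde; 5 diethyl (3-cyano-2-methylprop-2-en-1-yl)phosphonate (commercial E/Z mixture)
Product: 6 (2E,4E)-3-methyl-5-[(1S,6R)-2,2,6-trimethyl-7-oxabicyclo[4.1.0]heptan-1-yl]penta-2,4-dienenitrile
Conditions: NaH, THF, 0 to 20 °C; chromatography on Et3N-deactivated silica
Reagents that add atoms: none
Why: Horner–Wadsworth–Emmons olefination with the delocalised cyanophosphonate anion gives E at the new C7=C8 bond and mainly E at C9=C10 (the minor 2Z isomer is removed by chromatography); the oxirane is stable to the anion.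

Step 5
Reactants: 6 (2E,4E)-3-methyl-5-[(1S,6R)-2,2,6-trimethyl-7-oxabicyclo[4.1.0]heptan-1-yl]penta-2,4-dienenitrile
Product: 7 (2E,4E)-3-methyl-5-[(1S,6R)-2,2,6-trimethyl-7-oxabicyclo[4.1.0]heptan-1-yl]penta-2,4-dienal
Conditions: iBu2AlH (1.3 equiv), CH2Cl2/hexane, −78 °C; then wet SiO2
Reagents that add atoms: water, O
Why: Partial reduction of the nitrile by diisobutylaluminium hydride stops at the N-aluminio aldimine, which is hydrolysed on wet silica to the dienal; the acid-sensitive vinyl epoxide survives the cold, non-acidic work-up.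

Step 6
Reactants: 7 (2E,4E)-3-methyl-5-[(1S,6R)-2,2,6-trimethyl-7-oxabicyclo[4.1.0]heptan-1-yl]penta-2,4-dienal
Product: 8 (2E,4E)-3-methyl-5-[(3aS,7aR)-4,4,7a-trimethyl-2-oxohexahydro-1,3-benzodioxol-3a-yl]penta-2,4-dienal (cis-fused cyclic carbonate of the 5,6-diol)
Conditions: Pd2(dba)3·CHCl3 (2.5 mol %), P(OiPr)3 (20 mol %), CO2 (1 atm), THF, 20 °C
Reagents that add atoms: carbon dioxide, O=C=O
Why: Tsuji–Trost-type vinyl epoxide/CO2 cyclic carbonate formation: zerovalent palladium ionises the vinyl epoxide with inversion at C6, the C5 alkoxide captures CO2, and the carbonate oxygen closes the five-membered ring on the π-allyl terminus C6 anti to palladium (second inversion), so the cis-(5R,6S) diol is stored as its carbonate with net retention.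

Step 7
Reactants: 9 (2E,4E,6E)-2,7-dimethylocta-2,4,6-trienedial
Product: 10 (2E,4E,6E)-2,7-dimethylocta-2,4,6-triene-1,8-diol
Conditions: NaBH4, MeOH/THF, 0 °C
Reagents that add atoms: none
Why: Borohydride reduction of both conjugated aldehydes; the triene geometry is untouched and no stereocenter is formed.

Step 8
Reactants: 10 (2E,4E,6E)-2,7-dimethylocta-2,4,6-triene-1,8-diol
Product: 11 [(2E,4E,6E)-2,7-dimethylocta-2,4,6-triene-1,8-diyl]bis(triphenylphosphonium) dibromide
Conditions: PPh3·HBr (2.1 equiv), MeOH, 20 °C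
Reagents that add atoms: triphenylphosphine hydrobromide, [Br-].[PH+](c1ccccc1)(c1ccccc1)c1ccccc1
Why: Allylic alcohol to phosphonium salt formation: ionisation to the allylic cation and capture by triphenylphosphine at the primary terminus keeps the triene conjugated, the standard preparation of the C10 Wittig salt.

Step 9
Reactants: 11 [(2E,4E,6E)-2,7-dimethylocta-2,4,6-triene-1,8-diyl]bis(triphenylphosphonium) dibromide; 7 C15 epoxy dienal; 8 C15 carbonate dienal
Product: 14 (5R,6S,5'R,6'S)-5',6'-epoxy-5,6,5',6'-tetrahydro-β,β-carotene-5,6-diol, via C25 epoxy phosphonium bromide 12 (not isolated), via C40 epoxide carbonate 13 (not isolated)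
Conditions: NaN(SiMe3)2 (1.0 equiv), THF/DMF, −78 °C, then 7, to 0 °C; NaN(SiMe3)2 (1.0 equiv), −78 °C, then 8, to 20 °C; NaOMe (0.2 equiv), MeOH, 20 °C; work-up, then n-heptane, 90 °C, 2 h
Reagents that add atoms: none
Why: Two Wittig olefinations in sequence: the mono-ylide takes the epoxy dienal 7 first (so the carbonate, the better leaving group, is never carried on a conjugated ylide), the second equivalent of base and 8 complete the C40 chain, catalytic methoxide transesterifies the cyclic carbonate to free the cis-diol, and brief heating converges the 11Z/11'Z isomers to all-E; no stereocenter is touched.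

Step 10
Reactants: 14 (5R,6S,5'R,6'S)-5',6'-epoxy-5,6,5',6'-tetrahydro-β,β-carotene-5,6-diol
Product: 15 (5R,6S,5'R,8'S)-5',8'-epoxy-5,6,5',8'-tetrahydro-β,β-carotene-5,6-diol (target)
Conditions: 3,3'-bis(2,4,6-triisopropylphenyl)-1,1'-binaphthyl-2,2'-diyl hydrogen phosphate (5 mol %, the enantiomer that favours the 8'S epimer being chosen by trial), toluene, −40 °C; Et3N quench; preparative HPLC
Reagents that add atoms: none
Why: Proposed new method: the acid-catalysed 5,6-epoxide to 5,8-epoxide (furanoid) rearrangement of carotenoid epoxides is known and is the presumed biogenetic ring closure (protonation, C6'–O heterolysis to a polyenyl cation, 5-endo capture at C8' by the retained 5'-oxygen, so C5' stays R), and 5,6-diol end groups are inert to such mild acid; what is new is the use of a confined chiral phosphoric acid whose phosphate, hydrogen-bonded to the 5'-OH and ion-paired with the cation, is meant to fix the sense of the C7'–C8' twist and so favour the 8'S epimer over the roughly 1:1 mixture that mineral acid gives (closest known type: chiral-phosphate-controlled capture of allylic and benzylic cations by tethered oxygen nucleophiles).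

## Compound list

1 | β-cyclocitral (2,6,6-trimethylcyclohex-1-ene-1-carbaldehyde) | CC1=C(C=O)C(C)(C)CCC1 | starting material
2 | β-cyclogeraniol ((2,6,6-trimethylcyclohex-1-en-1-yl)methanol) | CC1=C(CO)C(C)(C)CCC1 | intermediate
3 | [(1R,6R)-2,2,6-trimethyl-7-oxabicyclo[4.1.0]heptan-1-yl]methanol | OC[C@]12C(C)(C)CCC[C@@]1(C)O2 | intermediate
4 | (1S,6R)-2,2,6-trimethyl-7-oxabicyclo[4.1.0]heptane-1-carbaldehyde | O=C[C@]12C(C)(C)CCC[C@@]1(C)O2 | intermediate
5 | diethyl (3-cyano-2-methylprop-2-en-1-yl)phosphonate (commercial E/Z mixture, E isomer drawn) | N#C/C=C(\C)CP(=O)(OCC)OCC | starting material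
6 | (2E,4E)-3-methyl-5-[(1S,6R)-2,2,6-trimethyl-7-oxabicyclo[4.1.0]heptan-1-yl]penta-2,4-dienenitrile | N#C/C=C(C)/C=C/[C@]12C(C)(C)CCC[C@@]1(C)O2 | intermediate
7 | (2E,4E)-3-methyl-5-[(1S,6R)-2,2,6-trimethyl-7-oxabicyclo[4.1.0]heptan-1-yl]penta-2,4-dienal | O=C/C=C(C)/C=C/[C@]12C(C)(C)CCC[C@@]1(C)O2 | intermediate
8 | (2E,4E)-3-methyl-5-[(3aS,7aR)-4,4,7a-trimethyl-2-oxohexahydro-1,3-benzodioxol-3a-yl]penta-2,4-dienal | O=C/C=C(C)/C=C/[C@]1(O2)C(C)(C)CCC[C@@]1(C)OC2=O | intermediate
9 | (2E,4E,6E)-2,7-dimethylocta-2,4,6-trienedial | O=C/C(C)=C/C=C/C=C(C)/C=O | starting material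
10 | (2E,4E,6E)-2,7-dimethylocta-2,4,6-triene-1,8-diol | OC/C(C)=C/C=C/C=C(C)/CO | intermediate
11 | [(2E,4E,6E)-2,7-dimethylocta-2,4,6-triene-1,8-diyl]bis(triphenylphosphonium) dibromide | c1ccccc1[P+](c1ccccc1)(c1ccccc1)C/C(C)=C/C=C/C=C(C)/C[P+](c1ccccc1)(c1ccccc1)c1ccccc1.[Br-].[Br-] | intermediate
12 | C25 epoxy phosphonium bromide, [(2E,4E,6E,8E,10E,12E)-2,7,11-trimethyl-13-[(1S,6R)-2,2,6-trimethyl-7-oxabicyclo[4.1.0]heptan-1-yl]trideca-2,4,6,8,10,12-hexaen-1-yl]triphenylphosphonium bromide (not isolated) | [Br-].c1ccccc1[P+](c1ccccc1)(c1ccccc1)C/C(C)=C/C=C/C=C(C)/C=C/C=C(C)/C=C/[C@]12C(C)(C)CCC[C@@]1(C)O2 | intermediate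
13 | C40 epoxide carbonate, (5R,6S,5'R,6'S)-5',6'-epoxy-5,6,5',6'-tetrahydro-β,β-carotene-5,6-diyl carbonate (not isolated) | CC(/C=C/C=C(C)/C=C/[C@]1(O2)C(C)(C)CCC[C@@]1(C)OC2=O)=C\C=C\C=C(C)\C=C\C=C(/C)\C=C\[C@]12C(C)(C)CCC[C@@]1(C)O2 | intermediate
14 | (5R,6S,5'R,6'S)-5',6'-epoxy-5,6,5',6'-tetrahydro-β,β-carotene-5,6-diol | CC(/C=C/C=C(C)/C=C/[C@]1(O)C(C)(C)CCC[C@@]1(C)O)=C\C=C\C=C(C)\C=C\C=C(/C)\C=C\[C@]12C(C)(C)CCC[C@@]1(C)O2 | intermediate
15 | (5R,6S,5'R,8'S)-5',8'-epoxy-5,6,5',8'-tetrahydro-β,β-carotene-5,6-diol | CC(/C=C/C=C(C)/C=C/[C@]1(O)C(C)(C)CCC[C@@]1(C)O)=C\C=C\C=C(C)\C=C\C=C(/C)[C@@H]1C=C2C(C)(C)CCC[C@@]2(C)O1 | target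

## Step count and risks

Total: 10 steps. Longest linear sequence: 8 steps (steps 1, 2, 3, 4, 5, 6, 9, 10; 1 → 2 → 3 → 4 → 6 → 7 → 8 → 14 → 15).

The three steps most likely to fail are steps 10, 9 and 6.

In step 10 the acid-catalysed ring closure itself is reliable, but the chiral acid may give little selectivity at C8'. The fallback closes the dihydrofuran before the chain is assembled and replaces catalyst control by separation and recycling. It sets out from 7: (1S)-(+)-10-camphorsulfonic acid (5 mol %) in CH2Cl2 at 0 °C rearranges the vinyl epoxide to (2E)-3-[(2S,7aR)-4,4,7a-trimethyl-2,4,5,6,7,7a-hexahydro-1-benzofuran-2-yl]but-2-enal F1 and its C2 epimer (2E)-3-[(2R,7aR)-4,4,7a-trimethyl-2,4,5,6,7,7a-hexahydro-1-benzofuran-2-yl]but-2-enal F2. These small diastereomers are separable on silica, and F2 is returned to the acid and re-equilibrated. F1 then takes the place of 7 in the sequence of step 9: with the mono-ylide of 11 it gives the C25 furanoid phosphonium bromide F3, whose ylide with 8 gives the C40 furanoid carbonate F4, and methanolysis of F4 gives 15 directly. The fallback comes back to the route at 15.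

In step 9 the sequential use of the two ends of 11 may give mostly the two symmetrical C40 products, or the ylide of 12 may open its remote epoxide. The fallback is a symmetrical two-directional assembly followed by desymmetrisation. It sets out from 7 and 11: two equivalents of 7 with 11 and NaOMe in CH2Cl2/MeOH, then heating in heptane, give the C2-symmetric (5R,6S,5'R,6'S)-5,6:5',6'-diepoxy-5,6,5',6'-tetrahydro-β,β-carotene F5. One of its two identical vinyl epoxides is then converted with Pd2(dba)3·CHCl3, P(OiPr)3 and CO2 in THF, stopped near 40 % conversion with recovered F5 recycled, to give 13. This comes back to the route at 13, which is isolated and methanolysed to 14 as in step 9.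

In step 6 zerovalent palladium may fail to ionise the vinyl epoxide at the hindered fully substituted C6, or the carbonate may not close there. The fallback is the SN1 hydration that nature presumably uses. It sets out from 7: 0.05 M H2SO4 in THF/water at 0 °C opens the epoxide to the C6 cation, which water captures on both faces. This gives (2E,4E)-5-[(1S,2R)-1,2-dihydroxy-2,6,6-trimethylcyclohexyl]-3-methylpenta-2,4-dienal F6 (cis-diol, retention) and its C1 epimer (2E,4E)-5-[(1R,2R)-1,2-dihydroxy-2,6,6-trimethylcyclohexyl]-3-methylpenta-2,4-dienal F7 (trans-diol), separated by chromatography. F6 takes the place of 8 in step 9 and, having no carbonate to cleave, gives 14 directly from the ylide of 12. The fallback comes back to the route at 14.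

## Further compounds

F1 | step 10 | (2E)-3-[(2S,7aR)-4,4,7a-trimethyl-2,4,5,6,7,7a-hexahydro-1-benzofuran-2-yl]but-2-enal | O=C\C=C(/C)[C@@H]1C=C2C(C)(C)CCC[C@@]2(C)O1
F2 | step 10 | (2E)-3-[(2R,7aR)-4,4,7a-trimethyl-2,4,5,6,7,7a-hexahydro-1-benzofuran-2-yl]but-2-enal | O=C\C=C(/C)[C@H]1C=C2C(C)(C)CCC[C@@]2(C)O1
F3 | step 10 | C25 furanoid phosphonium bromide, [(2E,4E,6E,8E,10E)-2,7-dimethyl-11-[(2S,7aR)-4,4,7a-trimethyl-2,4,5,6,7,7a-hexahydro-1-benzofuran-2-yl]dodeca-2,4,6,8,10-pentaen-1-yl]triphenylphosphonium bromide | [Br-].c1ccccc1[P+](c1ccccc1)(c1ccccc1)C/C(C)=C/C=C/C=C(C)/C=C/C=C(\C)[C@@H]1C=C2C(C)(C)CCC[C@@]2(C)O1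
F4 | step 10 | C40 furanoid carbonate, (5R,6S,5'R,8'S)-5',8'-epoxy-5,6,5',8'-tetrahydro-β,β-carotene-5,6-diyl carbonate | CC(/C=C/C=C(C)/C=C/[C@]1(O2)C(C)(C)CCC[C@@]1(C)OC2=O)=C\C=C\C=C(C)\C=C\C=C(/C)[C@@H]1C=C2C(C)(C)CCC[C@@]2(C)O1
F5 | step 9 | (5R,6S,5'R,6'S)-5,6:5',6'-diepoxy-5,6,5',6'-tetrahydro-β,β-carotene | CC(/C=C/C=C(C)/C=C/[C@]12C(C)(C)CCC[C@@]1(C)O2)=C\C=C\C=C(C)\C=C\C=C(/C)\C=C\[C@]12C(C)(C)CCC[C@@]1(C)O2
F6 | step 6 | (2E,4E)-5-[(1S,2R)-1,2-dihydroxy-2,6,6-trimethylcyclohexyl]-3-methylpenta-2,4-dienal | O=C/C=C(C)/C=C/[C@]1(O)C(C)(C)CCC[C@@]1(C)O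
F7 | step 6 | (2E,4E)-5-[(1R,2R)-1,2-dihydroxy-2,6,6-trimethylcyclohexyl]-3-methylpenta-2,4-dienal | O=C/C=C(C)/C=C/[C@@]1(O)C(C)(C)CCC[C@@]1(C)O
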